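Its constants were set for the occasion; what happens was integrated by code.

I started from what eats X.E.X.

    E + X → E.X (k1 = 18.3 L mol⁻¹ s⁻¹)
    X + E.X → X.E.X (k2 = 12.7 L mol⁻¹ s⁻¹)
    X + X.E.X → Z (k3 = 6.38 L mol⁻¹ s⁻¹)
    X + X.E.X → G (k4 = 6.82 L mol⁻¹ s⁻¹)
    E + X.E.X → D (k5 = 53.5 L mol⁻¹ s⁻¹)
    2 X → X2 (k6 = 5.03 L mol⁻¹ s⁻¹)

| setting | dawn | spring | noon | summer |
|---|---|---|---|---|
| E | 1.0 mM | 1.0 mM | 1.0 mM (fed, over 24.0 s) | 1.0 mM |
| X | 2.50 mM | 2.50 mM (fed, over 24.0 s) | 2.50 mM | 2.50 mM |
| time | 30 s | 30 s | 30 s |  |
| remark | a closed flask charged with all of it at once and left for 30 s | all but X at the start; X goes in evenly over 24.0 s, the run ends at 30 s | a stirred flask in which E is dosed at a steady rate over 24.0 s without added volume, worked up at 30 s | a single well-mixed tank run continuously and read at steady state, 30 s in it on average |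

- a species is counted by the E in it: one D counts as two
- two of one species on the left: rate k times its square, two consumed each time
- the stated concentrations are those of everything mixed, before any reaction; amounts are the same in each set-up
- the feed brings no volume worth counting
- run time (dawn): 30 s

* the set-up with the highest share of X.E.X in all that became X.E.X or Z or G or D, at the outlet or at the end ("none" if the first two lie within 2 percentage points) (dawn / spring / noon / summer / none)
* share of X.E.X in all that became X.E.X or Z or G or D, at the outlet or at the end, dawn
* share of X.E.X in all that became X.E.X or Z or G or D, at the outlet or at the end, spring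
* share of X.E.X in all that became X.E.X or Z or G or D, at the outlet or at the end, noon
* share of X.E.X in all that became X.E.X or Z or G or D, at the outlet or at the end, summer

- Counted by the step in which E meets X.E.X alone, at charged concentrations, the pseudo-first-order half-life of X.E.X against E, τ, was 13.0 s. This is shorter than the 43 s and 41 s of the two steps with X, and shorter than their joint 21.0 s, so I ranked the flasks by E.
- I set τ against the time t that X.E.X stands in the flask. The exposure Θ, the number of τ in t, was 2.32 for dawn.
- Θ is a ranking and not a yield: in dawn, E has a half-life of 15 s by its first step alone, shorter than the run, so the real exposure drifts below Θ.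
- With an even feed, the average portion arrives halfway through the dosing, so I gave spring and noon both an estimated 1.39, less than dawn. That put both above dawn, but my reckoning could not part them.
- The tank has dawn's Θ on average, so I ranked it no higher than dawn.
- The forecast named spring, which I could not do, with dawn 46.5%, spring 55.5%, noon 52% and summer 31%, saying “the tank holds E and X.E.X together for longest and does worst”.
- The simulation gave spring: dawn 46.8%, spring 56.9%, noon 51.9%, summer 30.5%. Spring and noon, at Θ 1.39, both read above dawn at 2.32. Summer, at the same 2.32, read below the dawn share.
- Noon read at 80 s instead has Θ 5.25, up from 1.39. Its share was 28.5%, down from 51.9%, with X.E.X at 9.26% and D at 19.1% of the E charged.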